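(All runs are simulated for substances that don't exist; scatter was added.)

The scavenger in Wednesday's flask cannot remove more acid than was charged to remove it. Each electrophile that meets a nucleophile gives one target and one acid set free, and one scavenger takes up one acid. I therefore carry the cover C, the concentration of acid a flask's scavenger can remove, which is its equivalents times the starting electrophile: 0.200 M for Wednesday's, 0.300 M for Thursday's, 0.440 M for Tuesday's.

in all of them: electrophile 0.40 M
- east: nucleophile 1.3 equiv; scavenger 0.67 equiv; run made earlier
- north-east: nucleophile 1.3 equiv; scavenger 1.7 equiv; run made earlier
- Wednesday's: nucleophile 1.30 equiv; scavenger 0.500 equiv; time 40 h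
- Thursday's: nucleophile 1.30 equiv; scavenger 0.750 equiv; time 40 h
- Tuesday's: nucleophile 1.30 equiv; scavenger 1.10 equiv; time 40 h

| run | time / h | electrophile / % | target / % |
|---|---|---|---|
| east | 1.50 | 84 | 18 |
| east | 2.50 | 74 | 26 |
| east | 4.00 | 70 | 31 |
| east | 8.00 | 58 | 42 |
| east | 12.0 | 50 | 52 |
| east | 20.0 | 43 | 58 |
| north-east | 1.50 | 83 | 18 |
| north-east | 2.50 | 73 | 23 |
| north-east | 4.00 | 67 | 31 |
| north-east | 8.00 | 57 | 42 |
| north-east | 12.0 | 51 | 50 |
| north-east | 20.0 | 45 | 54 |

(readings scatter by 1.5 percentage points)

1. part of the electrophile that has reacted at the end, Wednesday's
2. part of the electrophile that has reacted at the end, Thursday's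
3. part of the electrophile that has reacted at the end, Tuesday's
4. what raising the equivalents of scavenger from its lowest to its highest value here does to the part of the electrophile that has reacted (changes below 5 percentage points count as none) (it rises / no change / it falls)

At the first instants there is no acid; then the target step starts to set it free. The east and north-east runs, with different scavenger charges, stand at 43% and 45% electrophile at 20.0 h, a gap of 2 percentage points against a scatter of 1.5 points, so I read no effect of the amount while scavenger lasts.

For the middle I work with the fraction left. In east it falls by a factor 0.862 from 8.00 h to 12.0 h, and by 0.860 over the next stretch, twice as long. The reaction is slowing hard, and I take the nucleophile to be leaving as homo dimer.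

For the end, I allow east's last factor once more, as a guess, over the stretch to 40 h; that takes the fraction left to 37.0%, so I reckon 63.0% reacted and 0.252 M of acid made. Thursday's and Tuesday's covers are larger than that , so I expect that figure in both. Wednesday's cover is smaller, and the east readings show that much acid made by about 12.0 h, with 50.0% reacted. Acid made beyond the cover in Wednesday's can bind nucleophile, so I put Wednesday's between those two figures, a bracket of 13 points against the margin of 5 points, and my reckoning leaves the trend open.

The forecast says 58.5% for Wednesday's, 63% for Thursday's, 63% for Tuesday's and no change, reasoning “so scavenger has no visible effect while it lasts”.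

    2 nucleophile → homo dimer (k = 8.38 × 10⁻⁵ /M/s)
    nucleophile + acid set free ⇌ protonated nucleophile, settled at all times (K = 330 /M)
    acid set free + scavenger → scavenged by-product (k = 0.0173 /M/s)
    target → over-reaction product (k = 2.33 × 10⁻⁸ /s)
    electrophile + nucleophile → acid set free + target (k = 1.00 × 10⁻⁴ /M/s)
    nucleophile + acid set free ⇌ idle adduct, settled at all times (K = 10.5 /M)

The flasks give 60.1%, 62.7% and 62.2%, so no change, a shift of 2.2 points. Wednesday's made 0.0403 M of acid beyond its cover, with 0.013% of its scavenger left, and free acid, protonated nucleophile and idle adduct together stand at 0.0403 M. The neighbour flask has Wednesday's cover but 0.330 equiv of nucleophile, which is its limiting reagent, with 1.0% left. Its electrophile reacts to 26.2%, making 0.105 M of acid, less than the cover. The cover then leaves 47.5% of the scavenger, and that flask holds 48%.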